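## Structural features

The target is a two-unit flavan: an upper robinetinidol unit (A ring with only the 7-hydroxyl, pyran C ring, pyrogallol B ring) is joined through C4 to C8' of a lower (−)-epigallocatechin 3'-O-gallate unit (phloroglucinol-type D ring, pyran ring, pyrogallol ring, galloyl ester on O3'). The upper pyran carries three contiguous stereocentres, C2 (R), C3 (S) and C4 (S), in the 2,3-trans-3,4-trans arrangement, and the lower pyran carries the 2',3'-cis pair (2'R,3'R) of the natural catechin. Twelve free phenols make the final compound sensitive to air and base. The gallate is open to hydrolysis, transesterification and hydride reduction, and the electron-rich benzylic positions (C2, C4, C2') tolerate neither strong acid nor forcing hydrogenolysis. The real difficulty is the C4–C8' bond: it is flanked by ortho substituents on both sides, must go to C8' and not C6', and C4 must end up trans to the C3 hydroxyl. The lower flavan core with both of its stereocentres is an abundant natural product and its gallate is one esterification away, so only the upper heterocycle has to be built. The key step exploits the fact that C3 and C4 of the upper pyran are neighbours that can both be alkene carbons: C3=C4 of a flav-3-ene is closed by metathesis between a vinyl group on the C2 carbinol carbon and a 1,1-diarylethene whose aryl groups are ring A and ring D. By the CIP rules the ether carbon of the metathesis diene and C2 of the flav-3-ene carry the descriptor S, because the B-ring aryl outranks an sp2 carbon, and the descriptor becomes R only when C3 is oxygenated, with no change at the centre.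

## Logic of the disconnections

22 to 21: the twelve O–CH2Ph bonds are cut. Benzyl is the one group that masks every phenol, survives base, palladium, ruthenium and borane, and leaves in a single neutral hydrogenolysis. All oxidation-sensitive phenols stay hidden until the last step. The forward step must stop short of cleaving the benzylic C2–O1 and C2'–O1' bonds and must spare the ester.

21 to 19: the C3–O and C4–H bonds are removed, giving C3=C4. Both centres become blank and are recreated together by a syn addition on the face away from the C2 aryl group, which gives the 2,3-trans-3,4-trans triad. Three stereocentres reduce to one. The addition (through 20) must put boron on C3, must not reduce the ester, and the oxidation must not be strongly basic.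

19 to 18: the C3=C4 double bond is cut by retro-metathesis. The pyran ring falls back to an aryl allyl ether and a 1,1-diarylethene, and the awkward sp3 C4–C8' bond becomes a flat sp2–sp2 bond with no stereochemistry and no 4→6 isomer. The catalyst must close onto a hindered gem-diaryl alkene without isomerising or racemising the allylic ether.

18 to 12 and 17: the O1–C2 ether bond is cut. An aryl 1-arylallyl ether is what iridium-catalysed allylic substitution of a linear cinnamyl carbonate by a phenoxide gives, branched and enantioenriched. This bond is made after the carbon–carbon coupling and not before it. An aryl 1-arylallyl ether would be ionised by Pd(0), and a tethered vinyl group would trap the diazo intermediate of the coupling by dipolar cycloaddition. The hindered phenoxide of 12 must attack the substituted allyl terminus, and the product must not re-ionise.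

12 to 11, then 11 to 9 and 5: the O–Si bond and then the C4–C8' bond are cut. The bromine in 5 fixes the regiochemistry of the coupling. A triisopropylsilyl ether is chosen for the phenol because buffered fluoride removes it without touching the ester, the benzyl ethers or the acid-sensitive electron-rich alkene. The coupling (through 10) must work at a bromide with two ortho substituents, and its base must spare ester and silyl ether.

9 to 8, 7 and 6: the C=N, O–Si and O–CH2Ph bonds are cut in turn, back to 6. The only demand is selective benzylation of the 4-hydroxyl over the chelated 2-hydroxyl.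

5 to 4: the C8'–Br bond is cut. The halogen is placed on the complete, protected lower unit so that the ester and both stereocentres are in place before any metal chemistry. Bromination must choose C8' over C6' and over the two trialkoxyphenyl rings.

4 to 2 and 3, then 2 to 1: the ester C(=O)–O3' bond and then five O–CH2Ph bonds are cut. Both stereocentres of the lower unit come from 1, and the galloyl part is bought already benzylated as 3. Alkylating only the five phenols of the flavan core keeps the ester away from a long phenolate alkylation, and the secondary hydroxyl is inert to carbonate and benzyl bromide. The benzylation must not epimerise C2' or alkylate the D ring on carbon, and the esterification must acylate a hindered axial alcohol.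

17 to 16, 15, 14 and 13: the carbonate C–O bond, the ester oxidation level, the C=C bond and three O–CH2Ph bonds are cut. The alkene must be E, since the iridium step needs the linear E carbonate.

## Other disconnections considered

Alternative 1: The D ring is taken apart at C8'–C8a', C6'–C7' and C4a'–C8a'. In the forward sense, photochemical Wolff rearrangement of diazo ketone A3 gives a vinylketene that adds [2+2] to siloxyalkyne A2. Four-electron ring opening, six-electron ring closure and tautomerisation then give the seco lower unit A1.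
- In its favour: the D ring is formed with the upper unit already on the carbon that becomes C8'. There is no 6/8 question and no cross-coupling at a doubly ortho-substituted centre; on this point it is better than the chosen plan. O7' (silyl) and O8a' (free) come out differentiated, and the pericyclic cascade tolerates ethers and esters.
- Against it: it rebuilds a ring that 1 supplies. Both lower stereocentres must be made in an open chain, and A2 needs the complete upper unit with all three stereocentres before the key step. A1 carries C2' in the configuration opposite to the target, so the pyran must be closed with inversion at a carbinol bearing a trialkoxyphenyl group, where ionisation can scramble the centre.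
- Comparison: on structure it is equal in avoiding the 4→6 isomer and better in regiochemical certainty. On mechanism the risks are comparable. On step economy it is clearly worse, since it adds the whole lower unit and the earlier upper-unit stereochemistry to the count.

Alternative 2: The lower pyran is cut at C4'–C4a'. In the forward sense a Lewis acid activates the terminal epoxide of aryl ether A5, and the D-ring carbon ortho to the ether oxygen attacks the CH2 terminus to give A4 with a free 3'-hydroxyl.
- In its favour: C4a' is the only position of a very nucleophilic ring that can reach the epoxide. C3' is carried unchanged in the epoxide. The gallate is introduced late, so no ester has to survive alkoxide base or borane; on this point it is better than the chosen plan.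
- Against it: the hard part, the upper unit with its three stereocentres and the C4–aryl bond, is left unsolved and must exist before A5 is made. The Lewis acid meets an acid-labile interflavan bond and a benzylic ether at C2' that can ionise. Attack at the primary carbon (six-membered ring) competes with attack at the secondary carbon (five-membered ring).
- Comparison: on structure it builds what can be bought. On mechanism the cyclisation is shorter-lived but less chemoselective than metathesis in this setting. On step economy it is worse: the galloylation counts the same in both plans, but the lower unit has to be made de novo.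

Alternative 3: The upper C3 is removed, cutting both C2–C3 and C3–C4, which leaves 2,3-diarylbenzofuran A7. In the forward sense a chlorocarbene equivalent cyclopropanates the furan C2=C3 bond, and the chlorocyclopropane opens with loss of chloride to give flavylium chloride A6.
- In its favour: it uses the same flat sp2–sp2 logic for the C4–C8' bond and is equal to the chosen plan there. It avoids both the iridium etherification and the closure onto a hindered diarylethene, and up to the flavene oxidation level it is probably the shorter route.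
- Against it: the upper ring of A6 is achiral. C2 would have to be created by hydride addition to a planar cation and would converge on 19 together with its C2 epimer, controlled only by a remote chiral unit or a chiral hydride source. The carbene must also select a tetrasubstituted, diaryl-flanked furan bond among twelve benzyloxyarenes.
- Comparison: on structure the chosen plan is better, because C2 is fixed under catalyst control before the ring is closed. On mechanism carbon insertion into such a congested furan is less well founded than metathesis of 2-(1-arylvinyl)aryl allyl ethers. On step economy the alternative is equal or slightly better until the C2 epimers have to be separated.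

Key step: step 14

Assumption: the antipode of the phosphoramidite ligand used in step 13 is the one that delivers the (S)-ether; both antipodes are accessible, and the facial sense should be confirmed on a simple phenol first.

## Route

Step 1
Reactants: 1 (−)-epigallocatechin
Product: 2 5,7,3',4',5'-penta-O-benzyl-(−)-epigallocatechin
Conditions: BnBr (5.5 equiv), K2CO3 (6 equiv), Bu4NI (cat.), degassed DMF, −10 °C → rt
Reagents that add atoms: benzyl bromide, BrCc1ccccc1
Why: Williamson etherification of the five phenols with a carbonate base, which does not deprotonate the secondary 3-hydroxyl; exclusion of oxygen and low temperature hold back phenolate oxidation, C-benzylation of the D ring and C2 epimerisation.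

Step 2
Reactants: 2 5,7,3',4',5'-penta-O-benzyl-(−)-epigallocatechin; 3 3,4,5-tris(benzyloxy)benzoic acid
Product: 4 octa-O-benzyl-(−)-epigallocatechin gallate
Conditions: DCC (1.5 equiv), DMAP (0.3 equiv), CH2Cl2, 0 °C → rt
Reagents that add atoms: none
Why: Steglich esterification; the acylpyridinium formed with DMAP acylates the hindered axial 3-hydroxyl under neutral conditions that leave C2 and C3 untouched.

Step 3
Reactants: 4 octa-O-benzyl-(−)-epigallocatechin gallate
Product: 5 8-bromo-octa-O-benzyl-(−)-epigallocatechin gallate
Conditions: NBS (1.0 equiv), CH2Cl2, −78 → 0 °C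
Reagents that add atoms: N-bromosuccinimide, O=C1CCC(=O)N1Br
Why: Electrophilic aromatic bromination; the phloroglucinol-type D ring is by far the most nucleophilic arene, and benzylated catechins are known to brominate at C8 in preference to C6, which lies between two benzyloxy groups.

Step 4
Reactants: 6 2,4-dihydroxyacetophenone
Product: 7 4-benzyloxy-2-hydroxyacetophenone
Conditions: BnBr (1.05 equiv), K2CO3, acetone, reflux
Reagents that add atoms: benzyl bromide, BrCc1ccccc1
Why: Williamson etherification; the 2-hydroxyl is held in a hydrogen bond to the ketone and is much less nucleophilic, so monobenzylation at O4 should be selective.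

Step 5
Reactants: 7 4-benzyloxy-2-hydroxyacetophenone
Product: 8 4-benzyloxy-2-(triisopropylsilyloxy)acetophenone
Conditions: TIPSCl, imidazole, DMF, 50 °C
Reagents that add atoms: chlorotriisopropylsilane, CC(C)[Si](Cl)(C(C)C)C(C)C
Why: Standard silylation of a chelated phenol; the bulky silyl ether should withstand the basic coupling and is later removed by fluoride under conditions that spare everything else.

Step 6
Reactants: 8 4-benzyloxy-2-(triisopropylsilyloxy)acetophenone
Product: 9 N-tosylhydrazone of 8
Conditions: TsNHNH2, MeOH, 60 °C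
Reagents that add atoms: p-toluenesulfonyl hydrazide, Cc1ccc(cc1)S(=O)(=O)NN
Why: Condensation of a methyl ketone with a sulfonyl hydrazide under neutral conditions; the hydrazone geometry is of no consequence.

Step 7
Reactants: 9 N-tosylhydrazone of 8; 5 8-bromo-octa-O-benzyl-(−)-epigallocatechin gallate
Product: 11 1-(octa-O-benzyl-EGCG-8-yl)-1-[4-benzyloxy-2-(triisopropylsilyloxy)phenyl]ethene, via aryl diazoethane 10 (not isolated)
Conditions: Pd2(dba)3 (5 mol %), XPhos (20 mol %), LiOtBu (2.4 equiv), 1,4-dioxane, 90 °C
Reagents that add atoms: none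
Why: Barluenga coupling: base releases the diazo compound, the aryl-palladium bromide forms a carbene, the aryl group migrates and β-hydride elimination from the methyl group gives the 1,1-diarylethene. No allyl ether or other alkene is present at this stage, so neither π-allyl ionisation nor diazo–alkene cycloaddition can interfere.

Step 8
Reactants: 11 1-(octa-O-benzyl-EGCG-8-yl)-1-[4-benzyloxy-2-(triisopropylsilyloxy)phenyl]ethene
Product: 12 1-(octa-O-benzyl-EGCG-8-yl)-1-(4-benzyloxy-2-hydroxyphenyl)ethene
Conditions: TBAF (1.1 equiv), AcOH (1.2 equiv), THF, 0 °C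
Reagents that add atoms: none
Why: Fluoride cleavage of an aryl silyl ether; buffering with acetic acid keeps the medium from attacking the gallate, and no acid strong enough to protonate the electron-rich diarylethene is present.

Step 9
Reactants: 13 3,4,5-trihydroxybenzaldehyde
Product: 14 3,4,5-tris(benzyloxy)benzaldehyde
Conditions: BnBr (3.5 equiv), K2CO3, DMF, 60 °C
Reagents that add atoms: benzyl bromide, BrCc1ccccc1
Why: Williamson etherification of the three phenols.

Step 10
Reactants: 14 3,4,5-tris(benzyloxy)benzaldehyde
Product: 15 ethyl (E)-3-[3,4,5-tris(benzyloxy)phenyl]prop-2-enoate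
Conditions: Ph3P=CHCO2Et, toluene, 80 °C
Reagents that add atoms: (ethoxycarbonylmethylene)triphenylphosphorane, CCOC(=O)C=P(c1ccccc1)(c1ccccc1)c1ccccc1
Why: Wittig olefination with a stabilised ylide, which should give the E alkene needed for the linear allylic carbonate.

Step 11
Reactants: 15 ethyl (E)-3-[3,4,5-tris(benzyloxy)phenyl]prop-2-enoate
Product: 16 (E)-3-[3,4,5-tris(benzyloxy)phenyl]prop-2-en-1-ol
Conditions: DIBAL-H (2.5 equiv), CH2Cl2, −78 → 0 °C; Rochelle salt
Reagents that add atoms: none
Why: 1,2-Reduction of an enoate to the allylic alcohol by an aluminium hydride, with the alkene geometry retained.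

Step 12
Reactants: 16 (E)-3-[3,4,5-tris(benzyloxy)phenyl]prop-2-en-1-ol
Product: 17 (E)-3-[3,4,5-tris(benzyloxy)phenyl]allyl methyl carbonate
Conditions: ClCO2Me, pyridine, CH2Cl2, 0 °C
Reagents that add atoms: methyl chloroformate, COC(=O)Cl
Why: Acylation of a primary allylic alcohol to the carbonate, the standard leaving group for iridium-catalysed allylic substitution.

Step 13
Reactants: 12 1-(octa-O-benzyl-EGCG-8-yl)-1-(4-benzyloxy-2-hydroxyphenyl)ethene; 17 (E)-3-[3,4,5-tris(benzyloxy)phenyl]allyl methyl carbonate
Product: 18 1-(octa-O-benzyl-EGCG-8-yl)-1-{4-benzyloxy-2-[(S)-1-(3,4,5-tris(benzyloxy)phenyl)allyloxy]phenyl}ethene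
Conditions: LiOtBu (1.0 equiv), THF, 0 °C; then 17 (1.5 equiv), [Ir(cod)Cl]2 (2 mol %), binaphthol-derived N,N-bis(1-phenylethyl)phosphoramidite (4 mol %, pre-activated with n-PrNH2), THF, rt → 50 °C
Reagents that add atoms: none
Why: Iridium-catalysed asymmetric allylic etherification: the cyclometalated iridium–phosphoramidite catalyst ionises the linear carbonate and the lithium aryloxide attacks the aryl-substituted allyl terminus, giving the branched ether. The new stereocentre (S) is set by the ligand; the existing centres are remote.

Step 14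
Reactants: 18 1-(octa-O-benzyl-EGCG-8-yl)-1-{4-benzyloxy-2-[(S)-1-(3,4,5-tris(benzyloxy)phenyl)allyloxy]phenyl}ethene
Product: 19 (2S)-7-benzyloxy-2-[3,4,5-tris(benzyloxy)phenyl]-4-(octa-O-benzyl-EGCG-8-yl)-2H-chromene
Conditions: Hoveyda–Grubbs II (10 mol %), 1,4-benzoquinone (20 mol %), CH2Cl2 (0.005 M), 40 °C, argon sparge, dark
Reagents that add atoms: none
Why: Ring-closing olefin metathesis: the ruthenium carbene loads on the monosubstituted vinyl group of the allylic ether and adds intramolecularly across the 1,1-diarylethene; cycloreversion of the ruthenacyclobutane gives C3=C4 and a ruthenium methylidene that leaves as ethene. The closest known reaction type is the metathesis of allyl ethers of 2-(1-arylvinyl)phenols to 4-aryl-2H-chromenes. The one ring closed is the six-membered pyran (O1, C2, C3, C4, C4a, C8a), formed as an endocyclic trisubstituted alkene on an ortho-preorganised benzo template. No stereocentre is created; C2 (S) is a spectator because neither its C–H nor its C–O bond takes part. The step needs ring closure over dimerisation, which high dilution secures, helped by the fact that the gem-diaryl alkene cannot homodimerise and any vinyl–vinyl dimer remains a substrate. It also needs metathesis over ruthenium hydride isomerisation of the allylic ether, which benzoquinone suppresses. Moderate temperature and exclusion of light guard against electrocyclic opening of the 2H-chromene, which would scramble C2. Sparging removes ethene and drives the closure onto the hindered alkene.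

Step 15
Reactants: 19 (2S)-7-benzyloxy-2-[3,4,5-tris(benzyloxy)phenyl]-4-(octa-O-benzyl-EGCG-8-yl)-2H-chromene
Product: 21 dodeca-O-benzyl robinetinidol-(4α→8)-epigallocatechin gallate, via C3 alkylborane 20 (not isolated)
Conditions: BH3·THF (3 equiv), THF, 0 °C → rt; then NaBO3·4H2O, THF/H2O, rt
Reagents that add atoms: borane–tetrahydrofuran (boron of 20), [BH3-][O+]1CCCC1; sodium perborate (oxygen of 21), B(=O)O[O-].[Na+]
Why: Hydroboration–oxidation of a flav-3-ene: boron goes to the less substituted, non-benzylic C3 and hydrogen to C4 in a syn addition on the face opposite the C2 aryl group; oxidation proceeds with retention. This sets C3 (S) and C4 (S) as the 2,3-trans-3,4-trans triad, and perborate avoids the alkaline peroxide that would endanger the gallate.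

Step 16
Reactants: 21 dodeca-O-benzyl robinetinidol-(4α→8)-epigallocatechin gallate
Product: 22 robinetinidol-(4α→8)-epigallocatechin 3'-O-gallate (CNP0269431.1)
Conditions: H2 (1 atm), 20% Pd(OH)2/C, THF/MeOH, rt; filtration under argon
Reagents that add atoms: none
Why: Hydrogenolysis of twelve benzyl ethers under neutral conditions, as used for the last step of oligomeric flavan-3-ol syntheses; the ester, the interflavan C–C bond and the cyclic benzylic ethers should survive at ambient pressure and temperature.

## Compound list

1 | (−)-epigallocatechin | O[C@@H]1Cc2c(O)cc(O)cc2O[C@@H]1c1cc(O)c(O)c(O)c1 | starting material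
2 | 5,7,3',4',5'-penta-O-benzyl-(−)-epigallocatechin (free 3-OH) | O[C@@H]1Cc2c(OCc3ccccc3)cc(OCc3ccccc3)cc2O[C@@H]1c1cc(OCc2ccccc2)c(OCc2ccccc2)c(OCc2ccccc2)c1 | intermediate
3 | 3,4,5-tris(benzyloxy)benzoic acid | OC(=O)c1cc(OCc2ccccc2)c(OCc2ccccc2)c(OCc2ccccc2)c1 | starting material
4 | octa-O-benzyl-(−)-epigallocatechin gallate ("octa-O-benzyl-EGCG") | O=C(O[C@@H]1Cc2c(OCc3ccccc3)cc(OCc3ccccc3)cc2O[C@@H]1c1cc(OCc2ccccc2)c(OCc2ccccc2)c(OCc2ccccc2)c1)c1cc(OCc2ccccc2)c(OCc2ccccc2)c(OCc2ccccc2)c1 | intermediate
5 | 8-bromo-octa-O-benzyl-(−)-epigallocatechin gallate | O=C(O[C@@H]1Cc2c(OCc3ccccc3)cc(OCc3ccccc3)c(Br)c2O[C@@H]1c1cc(OCc2ccccc2)c(OCc2ccccc2)c(OCc2ccccc2)c1)c1cc(OCc2ccccc2)c(OCc2ccccc2)c(OCc2ccccc2)c1 | intermediate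
6 | 2,4-dihydroxyacetophenone | CC(=O)c1ccc(O)cc1O | starting material
7 | 4-benzyloxy-2-hydroxyacetophenone | CC(=O)c1ccc(OCc2ccccc2)cc1O | intermediate
8 | 4-benzyloxy-2-(triisopropylsilyloxy)acetophenone | CC(=O)c1ccc(OCc2ccccc2)cc1O[Si](C(C)C)(C(C)C)C(C)C | intermediate
9 | N-tosylhydrazone of 8 | CC(=NNS(=O)(=O)c1ccc(C)cc1)c1ccc(OCc2ccccc2)cc1O[Si](C(C)C)(C(C)C)C(C)C | intermediate
10 | 1-[4-benzyloxy-2-(triisopropylsilyloxy)phenyl]-1-diazoethane | CC(=[N+]=[N-])c1ccc(OCc2ccccc2)cc1O[Si](C(C)C)(C(C)C)C(C)C | intermediate (not isolated)
11 | 1-(octa-O-benzyl-EGCG-8-yl)-1-[4-benzyloxy-2-(triisopropylsilyloxy)phenyl]ethene | O=C(O[C@@H]1Cc2c(OCc3ccccc3)cc(OCc3ccccc3)c(C(=C)c3ccc(OCc4ccccc4)cc3O[Si](C(C)C)(C(C)C)C(C)C)c2O[C@@H]1c1cc(OCc2ccccc2)c(OCc2ccccc2)c(OCc2ccccc2)c1)c1cc(OCc2ccccc2)c(OCc2ccccc2)c(OCc2ccccc2)c1 | intermediate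
12 | 1-(octa-O-benzyl-EGCG-8-yl)-1-(4-benzyloxy-2-hydroxyphenyl)ethene | O=C(O[C@@H]1Cc2c(OCc3ccccc3)cc(OCc3ccccc3)c(C(=C)c3ccc(OCc4ccccc4)cc3O)c2O[C@@H]1c1cc(OCc2ccccc2)c(OCc2ccccc2)c(OCc2ccccc2)c1)c1cc(OCc2ccccc2)c(OCc2ccccc2)c(OCc2ccccc2)c1 | intermediate
13 | 3,4,5-trihydroxybenzaldehyde | O=Cc1cc(O)c(O)c(O)c1 | starting material
14 | 3,4,5-tris(benzyloxy)benzaldehyde | O=Cc1cc(OCc2ccccc2)c(OCc2ccccc2)c(OCc2ccccc2)c1 | intermediate
15 | ethyl (E)-3-[3,4,5-tris(benzyloxy)phenyl]prop-2-enoate | CCOC(=O)/C=C/c1cc(OCc2ccccc2)c(OCc2ccccc2)c(OCc2ccccc2)c1 | intermediate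
16 | (E)-3-[3,4,5-tris(benzyloxy)phenyl]prop-2-en-1-ol | OC/C=C/c1cc(OCc2ccccc2)c(OCc2ccccc2)c(OCc2ccccc2)c1 | intermediate
17 | (E)-3-[3,4,5-tris(benzyloxy)phenyl]allyl methyl carbonate | COC(=O)OC/C=C/c1cc(OCc2ccccc2)c(OCc2ccccc2)c(OCc2ccccc2)c1 | intermediate
18 | 1-(octa-O-benzyl-EGCG-8-yl)-1-{4-benzyloxy-2-[(S)-1-(3,4,5-tris(benzyloxy)phenyl)allyloxy]phenyl}ethene (metathesis diene) | O=C(O[C@@H]1Cc2c(OCc3ccccc3)cc(OCc3ccccc3)c(C(=C)c3ccc(OCc4ccccc4)cc3O[C@@H](C=C)c3cc(OCc4ccccc4)c(OCc4ccccc4)c(OCc4ccccc4)c3)c2O[C@@H]1c1cc(OCc2ccccc2)c(OCc2ccccc2)c(OCc2ccccc2)c1)c1cc(OCc2ccccc2)c(OCc2ccccc2)c(OCc2ccccc2)c1 | intermediate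
19 | (2S)-7-benzyloxy-2-[3,4,5-tris(benzyloxy)phenyl]-4-(octa-O-benzyl-EGCG-8-yl)-2H-chromene (benzylated 4-aryl flav-3-ene) | O=C(O[C@@H]1Cc2c(OCc3ccccc3)cc(OCc3ccccc3)c(C3=C[C@@H](c4cc(OCc5ccccc5)c(OCc5ccccc5)c(OCc5ccccc5)c4)Oc4cc(OCc5ccccc5)ccc34)c2O[C@@H]1c1cc(OCc2ccccc2)c(OCc2ccccc2)c(OCc2ccccc2)c1)c1cc(OCc2ccccc2)c(OCc2ccccc2)c(OCc2ccccc2)c1 | intermediate
20 | C3 alkylborane of the benzylated dimer (2,3-trans-3,4-trans, BH2 on C3) | O=C(O[C@@H]1Cc2c(OCc3ccccc3)cc(OCc3ccccc3)c([C@@H]3c4ccc(OCc5ccccc5)cc4O[C@H](c4cc(OCc5ccccc5)c(OCc5ccccc5)c(OCc5ccccc5)c4)[C@H]3B)c2O[C@@H]1c1cc(OCc2ccccc2)c(OCc2ccccc2)c(OCc2ccccc2)c1)c1cc(OCc2ccccc2)c(OCc2ccccc2)c(OCc2ccccc2)c1 | intermediate (not isolated)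
21 | dodeca-O-benzyl robinetinidol-(4α→8)-epigallocatechin gallate (2R,3S,4S; 2'R,3'R; free 3-OH) | O=C(O[C@@H]1Cc2c(OCc3ccccc3)cc(OCc3ccccc3)c([C@@H]3c4ccc(OCc5ccccc5)cc4O[C@H](c4cc(OCc5ccccc5)c(OCc5ccccc5)c(OCc5ccccc5)c4)[C@H]3O)c2O[C@@H]1c1cc(OCc2ccccc2)c(OCc2ccccc2)c(OCc2ccccc2)c1)c1cc(OCc2ccccc2)c(OCc2ccccc2)c(OCc2ccccc2)c1 | intermediate
22 | robinetinidol-(4α→8)-epigallocatechin 3'-O-gallate (CNP0269431.1) | O=C(O[C@@H]1Cc2c(O)cc(O)c([C@@H]3c4ccc(O)cc4O[C@H](c4cc(O)c(O)c(O)c4)[C@H]3O)c2O[C@@H]1c1cc(O)c(O)c(O)c1)c1cc(O)c(O)c(O)c1 | target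

## Step count and least certain steps

Total: 16 steps. Longest linear sequence: 9 steps (from 6 through steps 4, 5, 6, 7, 8, 13, 14, 15, 16; equally from 1 through steps 1, 2, 3, 7, 8, 13, 14, 15, 16). Compounds 7 and 14 are also offered commercially; buying them would remove steps 4 and 9.

**Step 14 (key step).** The closure onto the gem-diaryl alkene, whose D-ring substituent has two ortho groups, may stall. The carbene would then dimerise the vinyl groups or decompose to hydride species that shift the allylic ether double bond. Separately, reversible electrocyclic opening of the 2H-chromene product would erode the configuration at C2.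

Fallback, setting out from 7, 14 and 5 and returning at 19: Claisen–Schmidt condensation of 7 with 14 (KOH, EtOH) would give the 2'-hydroxychalcone F1. Oxa-Michael cyclisation (NaOAc, EtOH, reflux) would give the racemic flavanone F2, and condensation with tosyl hydrazide its N-tosylhydrazone F3. Palladium-catalysed coupling of F3 with 5 (Pd2(dba)3, XPhos, LiOtBu, dioxane) should insert the aryl group at C4 and eliminate β-hydride from C3. This gives 19 together with its C2 epimer F4. The two are diastereomers and would have to be separated, since this approach gives up control of C2.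

**Step 7.** Oxidative addition and aryl migration at a bromide with two ortho oxygen substituents may be slower than the unproductive decay of the diazo compound (azine or styrene formation), than hydrodebromination, or than palladium-mediated C–H arylation of a neighbouring benzyl ether. The alkoxide base may also strip the silyl group early or attack the gallate.

Fallback, setting out from 8 and returning at 11: enolisation and triflation (KHMDS, PhNTf2, THF, −78 °C) would give the enol triflate F5. Miyaura borylation (B2pin2, PdCl2(PPh3)2, KOPh, toluene) would give the α-aryl vinylboronate F6. Suzuki–Miyaura coupling of F6 with 5 (SPhos–Pd precatalyst, K3PO4, dioxane/H2O) would then form the same C4–C8' bond through transmetalation and not through a carbene.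

**Step 13.** The aryloxide of 12 is hindered by its ortho 1-arylvinyl group, so substitution may be slow. Reversible ionisation of the electron-rich product ether would lower the enantiomeric purity and leak material to the linear ether. The methoxide released from the carbonate may start to cleave the gallate; a tert-butyl carbonate would be the first adjustment.

Fallback, setting out from 14 and 12 and returning at 18: addition of vinylmagnesium bromide to 14 would give the racemic allylic alcohol F7. Lipase-catalysed acetylation (CAL-B, vinyl acetate) should convert the R enantiomer into the acetate F8 and leave the S alcohol behind. Mild methanolysis (K2CO3, MeOH) would free the (R)-alcohol F9. Mitsunobu etherification of 12 with F9 (PPh3, DIAD, toluene, 0 °C) would give 18 with inversion. Partial ionisation at this electron-rich benzylic centre remains the weak point of the fallback.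

**Step 15.** Borane may add slowly to the trisubstituted alkene, which is shielded on both faces by the perpendicular D ring. This would give time for reduction of the gallate or for β-elimination of the aryloxy group from the C3 borane, and the face selectivity set by the C2 aryl group may be incomplete.

Fallback, setting out from 19 and returning at 21: copper-catalysed protoboration (CuCl, Xantphos, NaOtBu cat., B2pin2, i-PrOH, THF) adds boron to C3 and copper to benzylic C4, followed by protonation with retention. It is a syn addition that does not touch esters and should give the isolable pinacol boronate F10. Oxidation of F10 with sodium perborate would give 21.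

## Further compounds

F1 | step 14 | (E)-1-(4-benzyloxy-2-hydroxyphenyl)-3-[3,4,5-tris(benzyloxy)phenyl]prop-2-en-1-one | O=C(/C=C/c1cc(OCc2ccccc2)c(OCc2ccccc2)c(OCc2ccccc2)c1)c1ccc(OCc2ccccc2)cc1O
F2 | step 14 | rac-7-benzyloxy-2-[3,4,5-tris(benzyloxy)phenyl]chroman-4-one | O=C1CC(c2cc(OCc3ccccc3)c(OCc3ccccc3)c(OCc3ccccc3)c2)Oc2cc(OCc3ccccc3)ccc12
F3 | step 14 | N-tosylhydrazone of F2 | Cc1ccc(cc1)S(=O)(=O)NN=C1CC(c2cc(OCc3ccccc3)c(OCc3ccccc3)c(OCc3ccccc3)c2)Oc2cc(OCc3ccccc3)ccc12
F4 | step 14 | (2R)-7-benzyloxy-2-[3,4,5-tris(benzyloxy)phenyl]-4-(octa-O-benzyl-EGCG-8-yl)-2H-chromene (C2 epimer of 19) | O=C(O[C@@H]1Cc2c(OCc3ccccc3)cc(OCc3ccccc3)c(C3=C[C@H](c4cc(OCc5ccccc5)c(OCc5ccccc5)c(OCc5ccccc5)c4)Oc4cc(OCc5ccccc5)ccc34)c2O[C@@H]1c1cc(OCc2ccccc2)c(OCc2ccccc2)c(OCc2ccccc2)c1)c1cc(OCc2ccccc2)c(OCc2ccccc2)c(OCc2ccccc2)c1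
F5 | step 7 | 1-[4-benzyloxy-2-(triisopropylsilyloxy)phenyl]vinyl trifluoromethanesulfonate | C=C(OS(=O)(=O)C(F)(F)F)c1ccc(OCc2ccccc2)cc1O[Si](C(C)C)(C(C)C)C(C)C
F6 | step 7 | 2-{1-[4-benzyloxy-2-(triisopropylsilyloxy)phenyl]vinyl}-4,4,5,5-tetramethyl-1,3,2-dioxaborolane | C=C(B1OC(C)(C)C(C)(C)O1)c1ccc(OCc2ccccc2)cc1O[Si](C(C)C)(C(C)C)C(C)C
F7 | step 13 | rac-1-[3,4,5-tris(benzyloxy)phenyl]prop-2-en-1-ol | OC(C=C)c1cc(OCc2ccccc2)c(OCc2ccccc2)c(OCc2ccccc2)c1
F8 | step 13 | (R)-1-[3,4,5-tris(benzyloxy)phenyl]allyl acetate | CC(=O)O[C@H](C=C)c1cc(OCc2ccccc2)c(OCc2ccccc2)c(OCc2ccccc2)c1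
F9 | step 13 | (R)-1-[3,4,5-tris(benzyloxy)phenyl]prop-2-en-1-ol | O[C@H](C=C)c1cc(OCc2ccccc2)c(OCc2ccccc2)c(OCc2ccccc2)c1
F10 | step 15 | C3 pinacol boronate of the benzylated dimer (2,3-trans-3,4-trans) | O=C(O[C@@H]1Cc2c(OCc3ccccc3)cc(OCc3ccccc3)c([C@@H]3c4ccc(OCc5ccccc5)cc4O[C@H](c4cc(OCc5ccccc5)c(OCc5ccccc5)c(OCc5ccccc5)c4)[C@H]3B6OC(C)(C)C(C)(C)O6)c2O[C@@H]1c1cc(OCc2ccccc2)c(OCc2ccccc2)c(OCc2ccccc2)c1)c1cc(OCc2ccccc2)c(OCc2ccccc2)c(OCc2ccccc2)c1
A1 | alternative 1 | seco lower unit: D-ring phenol with free 8a'-OH, 7'-O-TIPS, open C2'–C4' chain (2'-O-TBS, 3'-O-galloyl), upper unit on C8' | O=C(O[C@H](Cc2c(OCc9ccccc9)cc(O[Si](C(C)C)(C(C)C)C(C)C)c([C@@H]3c4ccc(OCc9ccccc9)cc4O[C@H](c4cc(OCc9ccccc9)c(OCc9ccccc9)c(OCc9ccccc9)c4)[C@H]3OCc9ccccc9)c2O)[C@@H](O[Si](C)(C)C(C)(C)C)c1cc(OCc9ccccc9)c(OCc9ccccc9)c(OCc9ccccc9)c1)c1cc(OCc9ccccc9)c(OCc9ccccc9)c(OCc9ccccc9)c1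
A2 | alternative 1 | penta-O-benzyl robinetinidol carrying a (triisopropylsilyloxy)ethynyl group at C4 | CC(C)[Si](OC#C[C@@H]1c2ccc(OCc9ccccc9)cc2O[C@H](c2cc(OCc9ccccc9)c(OCc9ccccc9)c(OCc9ccccc9)c2)[C@H]1OCc9ccccc9)(C(C)C)C(C)C
A3 | alternative 1 | (Z)-α-benzyloxy enone diazomethyl ketone carrying the C2'–C4' chain (2'-O-TBS, 3'-O-galloyl) | O=C(O[C@H](C/C=C(OCc9ccccc9)/C(=O)C=[N+]=[N-])[C@@H](O[Si](C)(C)C(C)(C)C)c1cc(OCc9ccccc9)c(OCc9ccccc9)c(OCc9ccccc9)c1)c1cc(OCc9ccccc9)c(OCc9ccccc9)c(OCc9ccccc9)c1
A4 | alternative 2 | benzylated robinetinidol-(4α→8)-epigallocatechin with free 3'-hydroxyl | O[C@@H]1Cc2c(OCc9ccccc9)cc(OCc9ccccc9)c([C@@H]3c4ccc(OCc9ccccc9)cc4O[C@H](c4cc(OCc9ccccc9)c(OCc9ccccc9)c(OCc9ccccc9)c4)[C@H]3OCc9ccccc9)c2O[C@@H]1c1cc(OCc9ccccc9)c(OCc9ccccc9)c(OCc9ccccc9)c1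
A5 | alternative 2 | D-ring aryl ether of an aryl(oxiranyl)methanol carrying the upper unit ortho to the ether oxygen | C1O[C@H]1[C@@H](c1cc(OCc9ccccc9)c(OCc9ccccc9)c(OCc9ccccc9)c1)Oc1cc(OCc9ccccc9)cc(OCc9ccccc9)c1[C@@H]1c2ccc(OCc9ccccc9)cc2O[C@H](c2cc(OCc9ccccc9)c(OCc9ccccc9)c(OCc9ccccc9)c2)[C@H]1OCc9ccccc9
A6 | alternative 3 | benzylated 4-(EGCG-8'-yl)flavylium chloride | O=C(O[C@@H]1Cc2c(OCc9ccccc9)cc(OCc9ccccc9)c(c3c4ccc(OCc9ccccc9)cc4[o+]c(c4cc(OCc9ccccc9)c(OCc9ccccc9)c(OCc9ccccc9)c4)c3)c2O[C@@H]1c1cc(OCc9ccccc9)c(OCc9ccccc9)c(OCc9ccccc9)c1)c1cc(OCc9ccccc9)c(OCc9ccccc9)c(OCc9ccccc9)c1.[Cl-]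
A7 | alternative 3 | 6-benzyloxy-2-[3,4,5-tris(benzyloxy)phenyl]-3-(octa-O-benzyl-EGCG-8-yl)benzofuran | O=C(O[C@@H]1Cc2c(OCc9ccccc9)cc(OCc9ccccc9)c(c3c(c4cc(OCc9ccccc9)c(OCc9ccccc9)c(OCc9ccccc9)c4)oc4cc(OCc9ccccc9)ccc34)c2O[C@@H]1c1cc(OCc9ccccc9)c(OCc9ccccc9)c(OCc9ccccc9)c1)c1cc(OCc9ccccc9)c(OCc9ccccc9)c(OCc9ccccc9)c1
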